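A ratio of 1.96 opens the reckoning: at the same clock time, 20.0 h or 19.99 h, the larch run, with twice the enzyme of the cedar run, has gone that many times further in the logarithm of its remaining substrate. The flask asked about has the larch charge.

| setting | larch | cedar | flask |
|---|---|---|---|
| substrate | 0.20 M | 0.20 M | 0.20 M |
| enzyme | 4.4 µM | 2.2 µM | 4.4 µM |
| remark | the very flask that is asked about, followed so far | run made earlier |  |

larch run (percent of the substrate charged)

| time / h | target / % | substrate / % |
|---|---|---|
| 2.50 | 24 | 74 |
| 8.00 | 58 | 40 |
| 12.0 | 73 | 26 |
| 20.0 | 87 | 15 |
| 30.0 | 89 | 10 |

cedar run (percent of the substrate charged)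

| time / d | target / % | substrate / % |
|---|---|---|
| 0.833 | 62 | 38 |
| 1.67 | 85 | 18 |
| 2.50 | 90 | 5 |
| 3.00 | 92 | 9 |
| 4.00 | 94 | 3 |

(scatter of a reading: 2 percentage points)

* apparent order in enzyme when 5.0% of the substrate are converted (percent change of the rate of making target for one percent more enzyme charged)

- candidate steps: substrate + enzyme -> target + enzyme; enzyme <-> dormant form

1. The main step first. Substrate meets enzyme and gives target, and the enzyme comes back unchanged. At a fixed conversion the rate therefore goes with the enzyme, and the order is one, as the opening ratio reads within its scatter.

2. Next comes the loss of enzyme to the dormant form, an off-cycle form. The larch pace falls from 0.120 /h in the first reading to 0.0817 /h between 8.00 h and 20.0 h, so my reading of the loss is 0.0304 /h. The early pace puts the 5.0% mark at 0.426 h. More enzyme reaches the mark sooner and arrives with less lost, so the order exceeds one by the drift, the loss rate times the time to the mark: 0.0129. One over that loss rate is 32.9 h, and the mark comes far earlier than that.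

3. Then the rest. Both charges hold the same substrate at the mark, so the substrate's part of the rate cancels. In my reckoning the drift also reads as the share of the catalyst gone dormant at the mark, hardly any, so the return from the dormant form is left out. My order is 1.01.

4. The forecast gives 1.01: “Rate is therefore proportional to enzyme, with a small correction.” Its decline is 0.02 per h against my 0.0304 /h, yet both print the same order.

5. The flask gives 1.0, and it reaches the mark at 0.507 h.

    substrate + enzyme → target + enzyme, rate k1*[substrate]^2*[enzyme]/(1 + ([substrate]/Kh1)^2) (0.0710 M, k = 17000 /M²/min)
    enzyme ⇌ dormant form (K = 1.10, k = 7.90 × 10⁻⁴ /min)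

Carried to that time, the drift is 0.0154, hardly any of the enzyme. Carried in proportion to 0.600 d, the same drift stands at 0.436, and the flask then holds 38.1% of its catalyst as dormant form.

The earlier runs and the new flask stem from a simulated flask with made-up constants; scatter was added.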